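## Retrosynthetic overview

1. The target is the (2R,3S,4S)-flavan-3,4-diol (2,3-trans, 3,4-cis). C4–OH comes from a C4 ketone by bulky hydride reduction. The C8 prenyl group comes from C8–Br by Stille coupling, placed after the oxidation because a prenyl group ortho to C7–OH would not survive DDQ.
2. Feature used: ring B with its C4' hydroxyl plus the chain C2–C3–C4 is the tyrosine skeleton (CH2 = C2, amino-bearing carbon = C3, CO2H = C4). The C4'–OH para to C2 allows C2–H to be oxidised to a para-quinone methide.
3. Key disconnection O1–C2: the C8a–OH of an (R)-alpha-hydroxydihydrochalcone captures that quinone methide, and C3 (from D-tyrosine) directs C2.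
4. Disconnection C4–C4a: the Weinreb amide of (R)-4-hydroxyphenyllactic acid plus an arylmagnesium from 5-methoxyresorcinol (Br at the future C8 by directed lithiation, I at the future C4a by iodination).
5. Ring order: rings A and B are bought, and ring C is the only ring formed (step 9).

Key step: step 9

Remark: flavonoid numbering (O1, C2, C3, C4, C4a, C5–C8, C8a, ring B primed) is also used for the open-chain precursors. The 4beta descriptor is read from the SMILES as (4S), cis to C3–OH.

## Route

Step 1
Reactants: 1 D-tyrosine
Product: 4 (R)-2-hydroxy-3-(4-hydroxyphenyl)propanoic acid, via diazonium carboxylate 2 (not isolated), via alpha-lactone 3 (not isolated)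
Conditions: NaNO2 (1.5 equiv, slow addition), 0.5 M H2SO4, H2O, 0 °C → rt
Reagents that add atoms: water, SMILES O
Why: Diazotisation of an alpha-amino acid with double inversion: the neighbouring carboxylate expels N2 from 2 with inversion to give alpha-lactone 3 and water opens 3 at the alkyl carbon with a second inversion, so the (R) centre (future C3) is retained, while slow nitrite addition at 0 °C keeps C-nitrosation of the ring B phenol minor.

Step 2
Reactants: 4 (R)-2-hydroxy-3-(4-hydroxyphenyl)propanoic acid
Product: 6 (R)-2-hydroxy-3-(4-hydroxyphenyl)-N-methoxy-N-methylpropanamide, via benzotriazol-1-yl ester 5 (not isolated)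
Conditions: MeNH(OMe)·HCl, EDC·HCl, HOBt, N-methylmorpholine, DMF, 0 °C → rt
Reagents that add atoms: N,O-dimethylhydroxylamine hydrochloride, SMILES CNOC.Cl
Why: Carbodiimide/HOBt amide coupling to the Weinreb amide: the free-based amine is a far better nucleophile towards active ester 5 than the phenol or the secondary alcohol, and an alpha-hydroxy acid cannot form an oxazolone, so the stereocentre is not at risk.

Step 3
Reactants: 6 (R)-2-hydroxy-3-(4-hydroxyphenyl)-N-methoxy-N-methylpropanamide
Product: 7 (R)-N-methoxy-2-(methoxymethoxy)-3-[4-(methoxymethoxy)phenyl]-N-methylpropanamide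
Conditions: MOMCl (4 equiv), i-Pr2NEt, Bu4NI (cat.), CH2Cl2, 0 °C → reflux
Reagents that add atoms: chloromethyl methyl ether, SMILES COCCl
Why: MOM acetal protection (O-alkylation with an alpha-chloro ether under a hindered amine base) caps both hydroxyls with the same acid-labile group that ring A will carry, and the weak base does not deprotonate the alpha carbon.

Step 4
Reactants: 8 5-methoxyresorcinol
Product: 9 1-methoxy-3,5-bis(methoxymethoxy)benzene
Conditions: MOMCl (2.5 equiv), i-Pr2NEt, CH2Cl2, 0 °C → rt
Reagents that add atoms: chloromethyl methyl ether, SMILES COCCl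
Why: The same MOM protection masks both phenols, and the two OMOM groups also serve as directing groups for the next step.

Step 5
Reactants: 9 1-methoxy-3,5-bis(methoxymethoxy)benzene
Product: 11 2-bromo-5-methoxy-1,3-bis(methoxymethoxy)benzene, via 2-lithioarene 10 (not isolated)
Conditions: n-BuLi (1.1 equiv), THF, 0 °C; then BrCH2CH2Br, −78 °C → rt
Reagents that add atoms: 1,2-dibromoethane, SMILES BrCCBr
Why: Directed ortho-metalation: the C–H between the two chelating OMOM groups (future C8) is lithiated in preference to the two C–H flanked by OMOM and the weaker director OMe, and aryllithium 10 takes bromine from 1,2-dibromoethane with loss of ethene.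

Step 6
Reactants: 11 2-bromo-5-methoxy-1,3-bis(methoxymethoxy)benzene
Product: 12 2-bromo-4-iodo-5-methoxy-1,3-bis(methoxymethoxy)benzene
Conditions: NIS (1.0 equiv), MeCN, 0 °C → rt, dark
Reagents that add atoms: N-iodosuccinimide, SMILES O=C1CCC(=O)N1I
Why: Electrophilic aromatic iodination: the two open positions are equivalent by symmetry and activated by three oxygen substituents, neutral NIS spares the MOM acetals, and one equivalent should stop at the monoiodide because that product is more crowded and less electron-rich.

Step 7
Reactants: 12 2-bromo-4-iodo-5-methoxy-1,3-bis(methoxymethoxy)benzene; 7 (R)-N-methoxy-2-(methoxymethoxy)-3-[4-(methoxymethoxy)phenyl]-N-methylpropanamide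
Product: 15 (R)-1-[3-bromo-6-methoxy-2,4-bis(methoxymethoxy)phenyl]-2-(methoxymethoxy)-3-[4-(methoxymethoxy)phenyl]propan-1-one, via arylmagnesium chloride 13 (not isolated), via chelated tetrahedral adduct 14 (not isolated)
Conditions: 12, i-PrMgCl·LiCl (1.05 equiv), THF, −20 °C; then 7, −20 °C → rt; then cold 0.5 M HCl
Reagents that add atoms: none
Why: Iodine–magnesium exchange followed by Weinreb ketone synthesis: exchange at C–I is much faster than at C–Br and is helped by the ortho OMOM group, the bromine is meta to magnesium so no aryne can form, and chelate 14 survives until the quench so that only one aryl group adds and the alpha stereocentre is left untouched.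

Step 8
Reactants: 15 tetra-MOM ketone
Product: 16 (R)-1-(3-bromo-2,4-dihydroxy-6-methoxyphenyl)-2-hydroxy-3-(4-hydroxyphenyl)propan-1-one
Conditions: 3 M HCl in MeOH, 45 °C
Reagents that add atoms: none
Why: Acid-catalysed acetal exchange (MOM methanolysis) frees all four hydroxyls at once and carries formaldehyde away as dimethoxymethane, while the hydrogen-bonded, electron-rich aryl ketone should enolise too slowly for the alpha centre to racemise.

Step 9
Reactants: 16 (R)-1-(3-bromo-2,4-dihydroxy-6-methoxyphenyl)-2-hydroxy-3-(4-hydroxyphenyl)propan-1-one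
Product: 18 (2R,3R)-8-bromo-3,7-dihydroxy-2-(4-hydroxyphenyl)-5-methoxychroman-4-one [(2R,3R)-8-bromo-5-O-methylaromadendrin], via para-quinone methide 17 (not isolated)
Conditions: DDQ (1.05 equiv), dry 1,4-dioxane (0.02 M), 4 Å molecular sieves, 20–40 °C, dark
Reagents that add atoms: none
Why: DDQ complexes the only unacylated, electron-rich phenol (ring B) and removes hydride from the para-benzylic C2–H together with the C4'–OH proton, giving para-quinone methide 17 and the hydroquinone of DDQ. The C8a–OH, held close to C2 by its hydrogen bond to the C4 carbonyl, adds to the exocyclic methide carbon and rearomatises ring B, which forms O1–C2 and closes ring C in a 6-exo-trig mode (the C2=C1' bond that is consumed lies outside the new ring). The closest known reaction type is the DDQ oxidative cyclisation of 2'-hydroxydihydrochalcones and of 1-(2-hydroxyphenyl)-3-(4-hydroxyphenyl)propanes to flavanones and flavans through para-quinone methides, with the C3 hydroxyl here as an added spectator. The new C2 centre is controlled by C3: allylic 1,3-strain puts C3–H in the plane of the methide, the acyl arm then delivers O1 to the face opposite C3–OH, and the chair-like transition state carries C3–OH and ring B both equatorial, giving (2R), 2,3-trans, which is also the thermodynamic isomer reachable by reversible opening of any cis product. The site of oxidation is secured because ring A is deactivated by the acyl group and bromine and carries no prenyl group, and the regiochemistry of closure is secured because C5 bears OMe, so C8a–OH is the only phenol ortho to the carbonyl. One equivalent of DDQ in a dry, base-free, non-nucleophilic solvent should limit tautomerisation of 17 through loss of C3–H, capture by solvent and further dehydrogenation.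

Step 10
Reactants: 18 (2R,3R)-8-bromo-5-O-methylaromadendrin
Product: 19 (2R,3R)-8-bromo-3,7-bis(tert-butyldimethylsilyloxy)-2-[4-(tert-butyldimethylsilyloxy)phenyl]-5-methoxychroman-4-one
Conditions: TBSCl (4.5 equiv), imidazole, DMF, rt
Reagents that add atoms: tert-butyldimethylsilyl chloride, SMILES CC(C)(C)[Si](C)(C)Cl
Why: Silyl ether formation with silyl chloride and imidazole covers the two phenols and the C3 alcohol; capping C4'–OH also blocks ring opening through the quinone methide and so locks C2, and the bulky C3 silyl ether prepares the facial bias for step 12.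

Step 11
Reactants: 19 tris-silylated 8-bromo ketone; 20 tributyl(3-methylbut-2-enyl)stannane
Product: 21 (2R,3R)-3,7-bis(tert-butyldimethylsilyloxy)-2-[4-(tert-butyldimethylsilyloxy)phenyl]-5-methoxy-8-(3-methylbut-2-enyl)chroman-4-one
Conditions: Pd(PPh3)4 (10 mol %), 20 (1.5 equiv), degassed toluene, 105 °C
Reagents that add atoms: none
Why: Stille coupling: zerovalent palladium inserts into C8–Br of a ring whose oxygen donors are partly tied up by the C4 carbonyl, the allylic stannane transmetalates readily, and C–C bond formation at the less hindered primary terminus of the prenylpalladium species should give the linear 3-methylbut-2-enyl group, while the neutral medium leaves silyl ethers, ketone, C2 and C3 untouched.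

Step 12
Reactants: 21 tris-silylated 8-prenyl ketone
Product: 23 (2R,3S,4S)-3,7-bis(tert-butyldimethylsilyloxy)-2-[4-(tert-butyldimethylsilyloxy)phenyl]-5-methoxy-8-(3-methylbut-2-enyl)chroman-4-ol, via lithium alkoxide 22 (not isolated)
Conditions: LiBH(s-Bu)3 (1.5 equiv), THF, −78 → −40 °C; then H2O
Reagents that add atoms: none
Why: Diastereoselective ketone reduction under steric approach control: the bulky trialkylborohydride approaches C4 along the pseudo-equatorial trajectory on the alpha face, anti to the beta-oriented C3 silyl ether, so the new hydroxyl is pushed into the pseudo-axial beta position, which sets (4S), 3,4-cis, and also avoids peri strain with C5–OMe.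

Step 13
Reactants: 23 tris-silylated 4beta-ol
Product: 24 5-O-methyl-8-prenylafzelechin-4beta-ol [(2R,3S,4S)-2-(4-hydroxyphenyl)-5-methoxy-8-(3-methylbut-2-enyl)chromane-3,4,7-triol]
Conditions: Bu4NF (3.5 equiv), AcOH (3.5 equiv), THF, 0 °C
Reagents that add atoms: none
Why: Fluoride-induced desilylation removes all three silyl groups, and buffering with acetic acid keeps the medium near neutral, so that neither acid ionisation of the benzylic C4–OH nor phenoxide-driven expulsion of it should disturb C4, C2 or the prenyl group.

## Compound list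

1 | D-tyrosine | N[C@H](Cc1ccc(O)cc1)C(=O)O | starting material
2 | (R)-diazonium carboxylate of tyrosine (formed in the flask) | N#[N+][C@H](Cc1ccc(O)cc1)C(=O)[O-] | intermediate
3 | (S)-3-(4-hydroxybenzyl)oxiran-2-one, alpha-lactone (formed in the flask) | O=C1O[C@H]1Cc1ccc(O)cc1 | intermediate
4 | (R)-2-hydroxy-3-(4-hydroxyphenyl)propanoic acid | O[C@H](Cc1ccc(O)cc1)C(=O)O | intermediate
5 | benzotriazol-1-yl (R)-2-hydroxy-3-(4-hydroxyphenyl)propanoate (formed in the flask) | O=C(On1nnc2ccccc12)[C@H](O)Cc1ccc(O)cc1 | intermediate
6 | (R)-2-hydroxy-3-(4-hydroxyphenyl)-N-methoxy-N-methylpropanamide | CON(C)C(=O)[C@H](O)Cc1ccc(O)cc1 | intermediate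
7 | (R)-N-methoxy-2-(methoxymethoxy)-3-[4-(methoxymethoxy)phenyl]-N-methylpropanamide | CON(C)C(=O)[C@H](OCOC)Cc1ccc(OCOC)cc1 | intermediate
8 | 5-methoxyresorcinol | COc1cc(O)cc(O)c1 | starting material
9 | 1-methoxy-3,5-bis(methoxymethoxy)benzene | COCOc1cc(OC)cc(OCOC)c1 | intermediate
10 | [4-methoxy-2,6-bis(methoxymethoxy)phenyl]lithium (formed in the flask) | [Li]c1c(OCOC)cc(OC)cc1OCOC | intermediate
11 | 2-bromo-5-methoxy-1,3-bis(methoxymethoxy)benzene | COCOc1cc(OC)cc(OCOC)c1Br | intermediate
12 | 2-bromo-4-iodo-5-methoxy-1,3-bis(methoxymethoxy)benzene | COc1cc(OCOC)c(Br)c(OCOC)c1I | intermediate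
13 | [3-bromo-6-methoxy-2,4-bis(methoxymethoxy)phenyl]magnesium chloride (formed in the flask) | COc1cc(OCOC)c(Br)c(OCOC)c1[Mg]Cl | intermediate
14 | chloromagnesium alkoxide of the N-methoxy-N-methyl hemiaminal, chelated tetrahedral adduct (formed in the flask) | COc1cc(OCOC)c(Br)c(OCOC)c1C(O[Mg]Cl)(N(C)OC)[C@H](OCOC)Cc1ccc(OCOC)cc1 | intermediate
15 | (R)-1-[3-bromo-6-methoxy-2,4-bis(methoxymethoxy)phenyl]-2-(methoxymethoxy)-3-[4-(methoxymethoxy)phenyl]propan-1-one | COc1cc(OCOC)c(Br)c(OCOC)c1C(=O)[C@H](OCOC)Cc1ccc(OCOC)cc1 | intermediate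
16 | (R)-1-(3-bromo-2,4-dihydroxy-6-methoxyphenyl)-2-hydroxy-3-(4-hydroxyphenyl)propan-1-one (key-step precursor) | COc1cc(O)c(Br)c(O)c1C(=O)[C@H](O)Cc1ccc(O)cc1 | intermediate
17 | (R)-para-quinone methide, 4-[3-(3-bromo-2,4-dihydroxy-6-methoxyphenyl)-2-hydroxy-3-oxopropylidene]cyclohexa-2,5-dien-1-one (formed in the flask) | COc1cc(O)c(Br)c(O)c1C(=O)[C@H](O)C=C1C=CC(=O)C=C1 | intermediate
18 | (2R,3R)-8-bromo-5-O-methylaromadendrin (key-step product) | COc1cc(O)c(Br)c2c1C(=O)[C@H](O)[C@@H](c1ccc(O)cc1)O2 | intermediate
19 | (2R,3R)-8-bromo-3,7-bis(tert-butyldimethylsilyloxy)-2-[4-(tert-butyldimethylsilyloxy)phenyl]-5-methoxychroman-4-one | COc1cc(O[Si](C)(C)C(C)(C)C)c(Br)c2c1C(=O)[C@H](O[Si](C)(C)C(C)(C)C)[C@@H](c1ccc(O[Si](C)(C)C(C)(C)C)cc1)O2 | intermediate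
20 | tributyl(3-methylbut-2-enyl)stannane | CCCC[Sn](CCCC)(CCCC)CC=C(C)C | starting material
21 | (2R,3R)-3,7-bis(tert-butyldimethylsilyloxy)-2-[4-(tert-butyldimethylsilyloxy)phenyl]-5-methoxy-8-(3-methylbut-2-enyl)chroman-4-one | COc1cc(O[Si](C)(C)C(C)(C)C)c(CC=C(C)C)c2c1C(=O)[C@H](O[Si](C)(C)C(C)(C)C)[C@@H](c1ccc(O[Si](C)(C)C(C)(C)C)cc1)O2 | intermediate
22 | lithium (2R,3S,4S)-4-alkoxide of 23 (formed in the flask) | COc1cc(O[Si](C)(C)C(C)(C)C)c(CC=C(C)C)c2c1[C@H](O[Li])[C@H](O[Si](C)(C)C(C)(C)C)[C@@H](c1ccc(O[Si](C)(C)C(C)(C)C)cc1)O2 | intermediate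
23 | (2R,3S,4S)-3,7-bis(tert-butyldimethylsilyloxy)-2-[4-(tert-butyldimethylsilyloxy)phenyl]-5-methoxy-8-(3-methylbut-2-enyl)chroman-4-ol | COc1cc(O[Si](C)(C)C(C)(C)C)c(CC=C(C)C)c2c1[C@H](O)[C@H](O[Si](C)(C)C(C)(C)C)[C@@H](c1ccc(O[Si](C)(C)C(C)(C)C)cc1)O2 | intermediate
24 | 5-O-methyl-8-prenylafzelechin-4beta-ol, (2R,3S,4S) | COc1cc(O)c(CC=C(C)C)c2c1[C@H](O)[C@H](O)[C@@H](c1ccc(O)cc1)O2 | target

## Step count

- Total step count: 13.
- Longest linear sequence: 10 steps (steps 1–3 and 7–13 from 1). The branch from 8 (steps 4–6 and 7–13) is equally long.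

## Steps most likely to fail

**Step 9.**
- Hydride abstraction may be slow because C2 sits next to an electron-poor carbinol carbon.
- The quinone methide may tautomerise by loss of the acidic C3–H, which would erase the tyrosine-derived configuration.
- The cyclised product may be dehydrogenated further.

The fallback makes the C2–O bond by epoxide opening instead of C–H oxidation, using the established chalcone-epoxide route to dihydroflavonols. It sets out from 12 and comes back at 18.
- Arylmagnesium 13, generated as in step 7, would be acylated with N-methoxy-N-methylacetamide to give 1-[3-bromo-6-methoxy-2,4-bis(methoxymethoxy)phenyl]ethan-1-one F1.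
- Claisen–Schmidt condensation of F1 with 4-(methoxymethoxy)benzaldehyde (KOH, EtOH, rt) would give the (E)-chalcone F2.
- Juliá–Colonna epoxidation (poly-L-leucine, urea–H2O2, DBU, THF) would give the (alphaR,betaS)-epoxychalcone F3.
- Methanolic HCl at 45 °C would remove the three MOM groups and let C8a–OH open the epoxide at benzylic C2 (6-endo). The C3–O bond stays untouched and the 2,3-trans isomer is favoured, giving 18.

**Step 11.**
- Oxidative addition of zerovalent palladium into the C8–Br bond, which is flanked by O1 and the bulky C7 silyl ether, may be slow enough for protodebromination to compete.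
- Transfer of the bulky prenyl group may occur with allylic transposition.

The fallback separates C–C bond formation from construction of the trisubstituted alkene. It sets out from 19 and comes back at 21.
- Stille coupling with the smaller and regiochemically unambiguous allyltributylstannane (Pd(PPh3)4, toluene, 105 °C) would give the 8-allyl ketone F4.
- Olefin cross metathesis of F4 with excess 2-methylbut-2-ene would give 21. Conditions: second-generation Grubbs catalyst, RuCl2(=CHPh)(PCy3)(H2IMes), CH2Cl2, 40 °C.

**Step 12.**
- Crowding by C5–OMe and the C3 silyl ether may stop the bulky hydride from reacting.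
- Facial selectivity may be poor.
- The basic reagent may trigger enolisation and opening of ring C.

The fallback replaces kinetic facial control by thermodynamic equilibration at C4. It sets out from 21 and comes back at 24.
- NaBH4 (THF/MeOH, 0 °C) should deliver hydride axially and give the 3,4-trans alcohol, the tris-silylated 4alpha-ol F5.
- Bu4NF/AcOH would free 5-O-methyl-8-prenylafzelechin-4alpha-ol F6.
- Dilute aqueous acetic acid in MeCN at 40 °C under argon would ionise C4–OH reversibly to the benzylic cation stabilised by O1, C5–OMe and C7–OH. This is the known mild-acid epimerisation of 3,4-trans to 3,4-cis flavan-3,4-diols.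
- 24 would then be separated by reversed-phase chromatography, and recovered F6 would be resubmitted.

## Further compounds

F1 | step 9 | 1-[3-bromo-6-methoxy-2,4-bis(methoxymethoxy)phenyl]ethan-1-one | COc1cc(OCOC)c(Br)c(OCOC)c1C(C)=O
F2 | step 9 | (E)-1-[3-bromo-6-methoxy-2,4-bis(methoxymethoxy)phenyl]-3-[4-(methoxymethoxy)phenyl]prop-2-en-1-one | COc1cc(OCOC)c(Br)c(OCOC)c1C(=O)/C=C/c1ccc(OCOC)cc1
F3 | step 9 | [3-bromo-6-methoxy-2,4-bis(methoxymethoxy)phenyl]{(2R,3S)-3-[4-(methoxymethoxy)phenyl]oxiran-2-yl}methanone | COc1cc(OCOC)c(Br)c(OCOC)c1C(=O)[C@@H]1O[C@H]1c1ccc(OCOC)cc1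
F4 | step 11 | (2R,3R)-8-allyl-3,7-bis(tert-butyldimethylsilyloxy)-2-[4-(tert-butyldimethylsilyloxy)phenyl]-5-methoxychroman-4-one | COc1cc(O[Si](C)(C)C(C)(C)C)c(CC=C)c2c1C(=O)[C@H](O[Si](C)(C)C(C)(C)C)[C@@H](c1ccc(O[Si](C)(C)C(C)(C)C)cc1)O2
F5 | step 12 | (2R,3S,4R)-3,7-bis(tert-butyldimethylsilyloxy)-2-[4-(tert-butyldimethylsilyloxy)phenyl]-5-methoxy-8-(3-methylbut-2-enyl)chroman-4-ol | COc1cc(O[Si](C)(C)C(C)(C)C)c(CC=C(C)C)c2c1[C@@H](O)[C@H](O[Si](C)(C)C(C)(C)C)[C@@H](c1ccc(O[Si](C)(C)C(C)(C)C)cc1)O2
F6 | step 12 | 5-O-methyl-8-prenylafzelechin-4alpha-ol, (2R,3S,4R) | COc1cc(O)c(CC=C(C)C)c2c1[C@@H](O)[C@H](O)[C@@H](c1ccc(O)cc1)O2
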